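**Strategy.** The target is cut at the enolised 1,3-diketone, between the enol CH (chain C-2) and the ketone carbon (chain C-1) that sits on C-1 of the cyclohexene ring. The key step exploits that chain C-2 is the α-carbon of a methyl ketone and chain C-1 a carboxyl-level carbon. A crossed Claisen C-acylation of the lithium enolate of silyl-protected dehydrozingerone by the acyl imidazolide of the cyclohexenecarboxylic acid joins both halves and delivers the chelated enol directly. The acid, with its three stereocentres, comes from an auxiliary-controlled endo Diels–Alder reaction of a 1-aryl-4-silyl diene, whose allylsilane then shifts the ring alkene into place.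

Key step: step 8

Remark: the target is read as the (1S,2S,6S)-cyclohex-3-ene, with the ring C-1 acyl group trans to the C-2 dimethoxyphenyl ring and cis to the C-6 hydroxymethoxyphenyl ring; the diketone is handled as its Z enol.

**Step 1**
Reactants: 1 coniferaldehyde
Product: 2 (E)-3-{3-methoxy-4-[(triisopropylsilyl)oxy]phenyl}prop-2-enal
Conditions: TIPSCl, imidazole, DMF, rt
Reagents that add atoms: triisopropylsilyl chloride, CC(C)[Si](Cl)(C(C)C)C(C)C
Why: Silyl ether protection of the phenol, which would otherwise quench the chromium reagent of step 2 and the Lewis acid of step 4.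

**Step 2**
Reactants: 2 (E)-3-{3-methoxy-4-[(triisopropylsilyl)oxy]phenyl}prop-2-enal
Product: 3 trimethyl[(1E,3E)-4-{3-methoxy-4-[(triisopropylsilyl)oxy]phenyl}buta-1,3-dien-1-yl]silane
Conditions: Me3SiCHBr2, CrCl2 (excess), THF, rt
Reagents that add atoms: (dibromomethyl)trimethylsilane, C[Si](C)(C)C(Br)Br
Why: Takai–Utimoto olefination, in which the geminal dichromium reagent adds to the aldehyde and eliminates to the (E)-vinylsilane while the existing E alkene is untouched.

**Step 3**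
Reactants: 4 (E)-3-(3,4-dimethoxyphenyl)prop-2-enoic acid, 5 (S)-4-benzyl-1,3-oxazolidin-2-one
Product: 7 (S)-4-benzyl-3-[(E)-3-(3,4-dimethoxyphenyl)prop-2-enoyl]-1,3-oxazolidin-2-one, via mixed pivalic anhydride 6 (not isolated)
Conditions: PivCl, Et3N, THF, −20 °C; then 5, LiCl, rt
Reagents that add atoms: none
Why: N-acylation of the oxazolidinone by a mixed anhydride under LiCl/Et3N, the hindered pivaloyl carbonyl steering attack to the cinnamoyl carbonyl.

**Step 4**
Reactants: 7 (S)-4-benzyl-3-[(E)-3-(3,4-dimethoxyphenyl)prop-2-enoyl]-1,3-oxazolidin-2-one, 3 trimethyl[(1E,3E)-4-{3-methoxy-4-[(triisopropylsilyl)oxy]phenyl}buta-1,3-dien-1-yl]silane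
Product: 8 (S)-4-benzyl-3-[(1S,2S,5R,6S)-6-(3,4-dimethoxyphenyl)-2-{3-methoxy-4-[(triisopropylsilyl)oxy]phenyl}-5-(trimethylsilyl)cyclohex-3-ene-1-carbonyl]-1,3-oxazolidin-2-one
Conditions: Et2AlCl (1.4 equiv), CH2Cl2, −30 to 0 °C; 1 M HCl quench
Reagents that add atoms: none
Why: Auxiliary-controlled, Lewis acid-promoted Diels–Alder reaction in which Et2AlCl chelates both imide carbonyls of s-cis 7, the diene adds to the α-carbon si face opposite the benzyl group (setting the acyl- and dimethoxyphenyl-bearing carbons, trans from the E alkene), the silicon-bearing diene terminus (largest HOMO coefficient, positive charge stabilised by aryl and β-silicon) bonds to the β-carbon, and the endo mode places the silyloxyaryl and Me3Si carbons cis to the acyl group.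

**Step 5**
Reactants: 8 (the Diels–Alder adduct)
Product: 9 (S)-4-benzyl-3-[(1S,2S,6S)-2-(3,4-dimethoxyphenyl)-6-{3-methoxy-4-[(triisopropylsilyl)oxy]phenyl}cyclohex-3-ene-1-carbonyl]-1,3-oxazolidin-2-one
Conditions: TFA, CH2Cl2, 0 °C
Reagents that add atoms: none
Why: Protodesilylation of an allylsilane with allylic shift (SE2′), in which the proton adds to the alkene carbon remote from silicon and loss of Me3Si from the β-silyl cation should place the double bond next to the dimethoxyphenyl-bearing carbon, deleting the C–Si stereocentre and leaving the other three untouched.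

**Step 6**
Reactants: 9 (the transposed imide)
Product: 11 (1S,2S,6S)-2-(3,4-dimethoxyphenyl)-6-{3-methoxy-4-[(triisopropylsilyl)oxy]phenyl}cyclohex-3-ene-1-carboxylic acid, via lithium percarboxylate 10 (not isolated)
Conditions: LiOH·H2O, 30% H2O2, THF/H2O, 0 °C; then aq. Na2SO3; then HCl to pH 2
Reagents that add atoms: hydrogen peroxide, OO
Why: Hydroperoxide cleavage of an N-acyloxazolidinone, in which the small α-effect nucleophile attacks the exocyclic carbonyl even when hindered and the α-stereocentre is not enolised at 0 °C, sulfite then reducing the percarboxylate to the acid.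

**Step 7**
Reactants: 12 dehydrozingerone
Product: 13 (E)-4-{3-methoxy-4-[(triisopropylsilyl)oxy]phenyl}but-3-en-2-one
Conditions: TIPSCl, imidazole, DMF, rt
Reagents that add atoms: triisopropylsilyl chloride, CC(C)[Si](Cl)(C(C)C)C(C)C
Why: Silyl ether protection of the phenol so that only the methyl ketone is deprotonated and acylated in step 8.

**Step 8**
Reactants: 11 (the cyclohexenecarboxylic acid), 13 (E)-4-{3-methoxy-4-[(triisopropylsilyl)oxy]phenyl}but-3-en-2-one
Product: 16 (2Z,4E)-1-[(1S,2S,6S)-2-(3,4-dimethoxyphenyl)-6-{3-methoxy-4-[(triisopropylsilyl)oxy]phenyl}cyclohex-3-en-1-yl]-3-hydroxy-5-{3-methoxy-4-[(triisopropylsilyl)oxy]phenyl}penta-2,4-dien-1-one, via acyl imidazolide 14 (not isolated), via lithium enolate 15 (not isolated)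
Conditions: CDI, THF, rt (11 to 14); 13 (3.3 equiv), LiN(SiMe3)2 (3.2 equiv), THF, −78 °C (to 15); 14 added to 15, −78 to −20 °C; aq. NH4Cl
Reagents that add atoms: none
Why: CDI converts 11 under neutral conditions into acyl imidazolide 14 while LiN(SiMe3)2 deprotonates the only enolisable position of 13 to the cross-conjugated enolate 15; the enolate carbon adds to the acyl carbon of 14, imidazolide leaves the tetrahedral intermediate, and further 15 deprotonates the new diketone to its chelated lithium diketonate (one more equivalent is taken up by the imidazole freed on activation). The closest known reaction type is the crossed Claisen condensation, run as C-acylation of a ketone lithium enolate with an N-acyl azolide. No ring is closed and no stereocentre is created; the three ring stereocentres of 11 are carried through. The step needs C- over O-acylation, which the lithium counter-ion in THF and the azolide leaving group favour, and 1,2-attack over Michael self-condensation of the enone, which the low temperature should secure. It also needs the configuration at ring C-1, α to the acyl donor, to hold: base-free activation excludes a ketene, no amide base is left in excess over the ketone, and the diketonate once formed is deprotonated at the enol CH and not at ring C-1. Aqueous NH4Cl should return the product as its hydrogen-bonded Z enol.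

**Step 9**
Reactants: 16 (the bis-silyl diketone)
Product: 17 (2Z,4E)-1-[(1S,2S,6S)-2-(3,4-dimethoxyphenyl)-6-(4-hydroxy-3-methoxyphenyl)cyclohex-3-en-1-yl]-3-hydroxy-5-(4-hydroxy-3-methoxyphenyl)penta-2,4-dien-1-one
Conditions: Bu4NF, AcOH, THF, 0 °C
Reagents that add atoms: none
Why: Fluoride cleavage of both aryl silyl ethers, buffered with acetic acid so that neither retro-Claisen cleavage nor epimerisation at ring C-1 by phenoxide or diketonate is expected.

**Compound list**
1 | coniferaldehyde, (E)-3-(4-hydroxy-3-methoxyphenyl)prop-2-enal | COc1cc(/C=C/C=O)ccc1O | starting material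
2 | (E)-3-{3-methoxy-4-[(triisopropylsilyl)oxy]phenyl}prop-2-enal | COc1cc(/C=C/C=O)ccc1O[Si](C(C)C)(C(C)C)C(C)C | intermediate
3 | trimethyl[(1E,3E)-4-{3-methoxy-4-[(triisopropylsilyl)oxy]phenyl}buta-1,3-dien-1-yl]silane | COc1cc(/C=C/C=C/[Si](C)(C)C)ccc1O[Si](C(C)C)(C(C)C)C(C)C | intermediate
4 | (E)-3-(3,4-dimethoxyphenyl)prop-2-enoic acid | COc1ccc(/C=C/C(=O)O)cc1OC | starting material
5 | (S)-4-benzyl-1,3-oxazolidin-2-one | O=C1N[C@@H](Cc2ccccc2)CO1 | starting material
6 | (E)-3-(3,4-dimethoxyphenyl)prop-2-enoic pivalic anhydride | COc1ccc(/C=C/C(=O)OC(=O)C(C)(C)C)cc1OC | intermediate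
7 | (S)-4-benzyl-3-[(E)-3-(3,4-dimethoxyphenyl)prop-2-enoyl]-1,3-oxazolidin-2-one | COc1ccc(/C=C/C(=O)N2[C@@H](Cc3ccccc3)COC2=O)cc1OC | intermediate
8 | (S)-4-benzyl-3-[(1S,2S,5R,6S)-6-(3,4-dimethoxyphenyl)-2-{3-methoxy-4-[(triisopropylsilyl)oxy]phenyl}-5-(trimethylsilyl)cyclohex-3-ene-1-carbonyl]-1,3-oxazolidin-2-one (acyl, silyloxyaryl and Me3Si groups mutually cis, dimethoxyphenyl trans to them) | O=C(N1[C@@H](Cc2ccccc2)COC1=O)[C@@H]3[C@@H](c4ccc(OC)c(OC)c4)[C@H]([Si](C)(C)C)C=C[C@@H]3c5ccc(O[Si](C(C)C)(C(C)C)C(C)C)c(OC)c5 | intermediate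
9 | (S)-4-benzyl-3-[(1S,2S,6S)-2-(3,4-dimethoxyphenyl)-6-{3-methoxy-4-[(triisopropylsilyl)oxy]phenyl}cyclohex-3-ene-1-carbonyl]-1,3-oxazolidin-2-one | O=C(N1[C@@H](Cc2ccccc2)COC1=O)[C@@H]3[C@@H](c4ccc(OC)c(OC)c4)C=CC[C@@H]3c5ccc(O[Si](C(C)C)(C(C)C)C(C)C)c(OC)c5 | intermediate
10 | lithium (1S,2S,6S)-2-(3,4-dimethoxyphenyl)-6-{3-methoxy-4-[(triisopropylsilyl)oxy]phenyl}cyclohex-3-ene-1-carboperoxoate | [Li+].[O-]OC(=O)[C@@H]3[C@@H](c4ccc(OC)c(OC)c4)C=CC[C@@H]3c5ccc(O[Si](C(C)C)(C(C)C)C(C)C)c(OC)c5 | intermediate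
11 | (1S,2S,6S)-2-(3,4-dimethoxyphenyl)-6-{3-methoxy-4-[(triisopropylsilyl)oxy]phenyl}cyclohex-3-ene-1-carboxylic acid | OC(=O)[C@@H]3[C@@H](c4ccc(OC)c(OC)c4)C=CC[C@@H]3c5ccc(O[Si](C(C)C)(C(C)C)C(C)C)c(OC)c5 | intermediate
12 | dehydrozingerone, (E)-4-(4-hydroxy-3-methoxyphenyl)but-3-en-2-one | CC(=O)/C=C/c1ccc(O)c(OC)c1 | starting material
13 | (E)-4-{3-methoxy-4-[(triisopropylsilyl)oxy]phenyl}but-3-en-2-one | CC(=O)/C=C/c1ccc(O[Si](C(C)C)(C(C)C)C(C)C)c(OC)c1 | intermediate
14 | [(1S,2S,6S)-2-(3,4-dimethoxyphenyl)-6-{3-methoxy-4-[(triisopropylsilyl)oxy]phenyl}cyclohex-3-en-1-yl](1H-imidazol-1-yl)methanone | O=C(n1ccnc1)[C@@H]3[C@@H](c4ccc(OC)c(OC)c4)C=CC[C@@H]3c5ccc(O[Si](C(C)C)(C(C)C)C(C)C)c(OC)c5 | intermediate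
15 | lithium (E)-4-{3-methoxy-4-[(triisopropylsilyl)oxy]phenyl}buta-1,3-dien-2-olate | [Li+].[O-]C(=C)/C=C/c1ccc(O[Si](C(C)C)(C(C)C)C(C)C)c(OC)c1 | intermediate
16 | (2Z,4E)-1-[(1S,2S,6S)-2-(3,4-dimethoxyphenyl)-6-{3-methoxy-4-[(triisopropylsilyl)oxy]phenyl}cyclohex-3-en-1-yl]-3-hydroxy-5-{3-methoxy-4-[(triisopropylsilyl)oxy]phenyl}penta-2,4-dien-1-one | COc1cc(/C=C/C(O)=C/C(=O)[C@@H]2[C@@H](c3ccc(OC)c(OC)c3)C=CC[C@@H]2c2ccc(O[Si](C(C)C)(C(C)C)C(C)C)c(OC)c2)ccc1O[Si](C(C)C)(C(C)C)C(C)C | intermediate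
17 | (2Z,4E)-1-[(1S,2S,6S)-2-(3,4-dimethoxyphenyl)-6-(4-hydroxy-3-methoxyphenyl)cyclohex-3-en-1-yl]-3-hydroxy-5-(4-hydroxy-3-methoxyphenyl)penta-2,4-dien-1-one | COc1cc(/C=C/C(O)=C/C(=O)[C@@H]2[C@@H](c3ccc(OC)c(OC)c3)C=CC[C@@H]2c2ccc(O)c(OC)c2)ccc1O | target

**Total step count:** 9. **Longest linear sequence:** 7 steps (1, 2, 4, 5, 6, 8, 9).

**Steps most likely to fail**

Step 4. The β-aryl dienophile and the 1,4-disubstituted diene may combine too slowly, and the aluminium Lewis acid may ionise the electron-rich diene, leading to desilylative Michael addition, oligomerisation or loss of endo and regiocontrol. The fallback changes the dienophile to a 1,2-ketol template under chiral copper catalysis; it sets out from diene 3 and returns at acid 11. Veratraldehyde and 3-hydroxy-3-methylbutan-2-one are condensed (LiOH, MeOH/H2O) to (E)-1-(3,4-dimethoxyphenyl)-4-hydroxy-4-methylpent-1-en-3-one F1. F1 and 3 with catalytic Cu(OTf)2 and (R,R)-t-Bu-box in CH2Cl2 should give the ketol cycloadduct F2; the ligand enantiomer is the one that, on the square-planar chelate model of divalent copper, leaves the si face of the α-carbon open. TFA as in step 5 should move the alkene to give the ketol F3, and NaIO4 in MeOH/H2O cleaves the α-ketol to 11 and acetone.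

Step 8. The hindered acyl imidazolide may add slowly, so that O-acylation, enolisation of 14 with loss of the ring C-1 configuration, or self-condensation of the enolate compete. The fallback forms the same carbon–carbon bond with an acetylide in place of the enolate; it sets out from acid 11 and aldehyde 2 and returns at 16.
- Acid 11 is converted (CDI, then MeNHOMe·HCl) into the Weinreb amide F4.
- Aldehyde 2 is homologated (Me3SiC(Li)N2, THF, −78 °C to rt, Colvin rearrangement) to the enyne triisopropyl{2-methoxy-4-[(E)-but-1-en-3-yn-1-yl]phenoxy}silane F5.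
- The lithium acetylide of F5 (n-BuLi, THF, −78 °C) adds to F4 to give the ynone F6.
- Et2NH adds to the alkyne β-carbon to give the enaminone F7 (enamine geometry immaterial).
- Aqueous oxalic acid in THF hydrolyses F7 to diketone 16.

Step 6. Hydroperoxide may attack the endocyclic carbamate carbonyl of the very hindered imide, or the aryl silyl ether may be partly lost in the basic peroxide medium. The fallback removes the auxiliary reductively; it sets out from 9 and returns at 11. LiBH4 (THF, one equivalent of H2O, 0 °C) gives the primary alcohol F8 and the free auxiliary. TEMPO/PhI(OAc)2 oxidises F8 to the aldehyde F9, and NaClO2, NaH2PO4 and 2-methylbut-2-ene (Pinnick oxidation) give 11.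

**Further compounds**
F1 | step 4 | (E)-1-(3,4-dimethoxyphenyl)-4-hydroxy-4-methylpent-1-en-3-one | COc1ccc(/C=C/C(=O)C(C)(C)O)cc1OC
F2 | step 4 | 1-[(1S,2S,5R,6S)-6-(3,4-dimethoxyphenyl)-2-{3-methoxy-4-[(triisopropylsilyl)oxy]phenyl}-5-(trimethylsilyl)cyclohex-3-en-1-yl]-2-hydroxy-2-methylpropan-1-one | CC(C)(O)C(=O)[C@@H]3[C@@H](c4ccc(OC)c(OC)c4)[C@H]([Si](C)(C)C)C=C[C@@H]3c5ccc(O[Si](C(C)C)(C(C)C)C(C)C)c(OC)c5
F3 | step 4 | 1-[(1S,2S,6S)-2-(3,4-dimethoxyphenyl)-6-{3-methoxy-4-[(triisopropylsilyl)oxy]phenyl}cyclohex-3-en-1-yl]-2-hydroxy-2-methylpropan-1-one | CC(C)(O)C(=O)[C@@H]3[C@@H](c4ccc(OC)c(OC)c4)C=CC[C@@H]3c5ccc(O[Si](C(C)C)(C(C)C)C(C)C)c(OC)c5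
F4 | step 8 | (1S,2S,6S)-2-(3,4-dimethoxyphenyl)-N-methoxy-6-{3-methoxy-4-[(triisopropylsilyl)oxy]phenyl}-N-methylcyclohex-3-ene-1-carboxamide | CON(C)C(=O)[C@@H]3[C@@H](c4ccc(OC)c(OC)c4)C=CC[C@@H]3c5ccc(O[Si](C(C)C)(C(C)C)C(C)C)c(OC)c5
F5 | step 8 | triisopropyl{2-methoxy-4-[(E)-but-1-en-3-yn-1-yl]phenoxy}silane | C#C/C=C/c1ccc(O[Si](C(C)C)(C(C)C)C(C)C)c(OC)c1
F6 | step 8 | (E)-1-[(1S,2S,6S)-2-(3,4-dimethoxyphenyl)-6-{3-methoxy-4-[(triisopropylsilyl)oxy]phenyl}cyclohex-3-en-1-yl]-5-{3-methoxy-4-[(triisopropylsilyl)oxy]phenyl}pent-4-en-2-yn-1-one | O=C(C#C/C=C/c1ccc(O[Si](C(C)C)(C(C)C)C(C)C)c(OC)c1)[C@@H]3[C@@H](c4ccc(OC)c(OC)c4)C=CC[C@@H]3c5ccc(O[Si](C(C)C)(C(C)C)C(C)C)c(OC)c5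
F7 | step 8 | (4E)-3-(diethylamino)-1-[(1S,2S,6S)-2-(3,4-dimethoxyphenyl)-6-{3-methoxy-4-[(triisopropylsilyl)oxy]phenyl}cyclohex-3-en-1-yl]-5-{3-methoxy-4-[(triisopropylsilyl)oxy]phenyl}penta-2,4-dien-1-one | CCN(CC)C(/C=C/c1ccc(O[Si](C(C)C)(C(C)C)C(C)C)c(OC)c1)=CC(=O)[C@@H]3[C@@H](c4ccc(OC)c(OC)c4)C=CC[C@@H]3c5ccc(O[Si](C(C)C)(C(C)C)C(C)C)c(OC)c5
F8 | step 6 | [(1S,2S,6S)-2-(3,4-dimethoxyphenyl)-6-{3-methoxy-4-[(triisopropylsilyl)oxy]phenyl}cyclohex-3-en-1-yl]methanol | OC[C@@H]3[C@@H](c4ccc(OC)c(OC)c4)C=CC[C@@H]3c5ccc(O[Si](C(C)C)(C(C)C)C(C)C)c(OC)c5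
F9 | step 6 | (1S,2S,6S)-2-(3,4-dimethoxyphenyl)-6-{3-methoxy-4-[(triisopropylsilyl)oxy]phenyl}cyclohex-3-ene-1-carbaldehyde | O=C[C@@H]3[C@@H](c4ccc(OC)c(OC)c4)C=CC[C@@H]3c5ccc(O[Si](C(C)C)(C(C)C)C(C)C)c(OC)c5
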